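**Retrosynthetic overview**
1. The target is read as 1β,6α-diacetoxy-9α-hydroxydrim-7-ene-11,12-dial. The C6 acetate is added last, and the C9 hydroxyl with the C7=C8 bond comes from Rubottom oxidation of the C11 dienol ether of a drim-8-en-11-al.
2. The 5α-H and 6α-OH pair comes from α-face hydroboration of a C5=C6 alkene.
3. Ring B (C5–C6–C7–C8–C9–C10) is cut at C7–C8 and C9–C10 by a Diels–Alder disconnection into a ring-A diene (C10=C5–C6=C7) and 4,4-diethoxybut-2-ynal.
4. The feature that allows this: the two formyl carbons C11 and C12 sit on adjacent ring-B atoms C9 and C8 (a masked but-2-ynedial), ring B meets ring A only through the C5–C10 bond, and the C1 oxygen of ring A is allylic to the diene terminus C10 and can steer the face of attack.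
5. Ring order: ring A is bought as a cyclohexane-1,3-dione and elaborated (Stork–Danheiser vinylation, CBS reduction); ring B is the only ring closed in the route and is closed last, in step 6.

Key step: step 6

Remark: drimane numbering is used for all bicyclic compounds (ring A = C1–C5, C10; ring B = C5–C10; C11 on C9, C12 on C8), with α/β relative to the β C10 methyl. 4,4-Dimethylcyclohexane-1,3-dione and 4,4-diethoxybut-2-ynal are assumed to be commercial.

**Route**

Step 1
Reactants: 1 4,4-dimethylcyclohexane-1,3-dione
Product: 2 2,4,4-trimethylcyclohexane-1,3-dione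
Conditions: MeI, K2CO3, acetone, reflux
Reagents that add atoms: iodomethane, CI
Why: C-alkylation of the stabilised 1,3-diketone enolate at C2, the only doubly activated carbon, and the new centre is epimerisable and becomes sp2 later, so no stereocontrol is needed.

Step 2
Reactants: 2 2,4,4-trimethylcyclohexane-1,3-dione
Product: 3 3-isobutoxy-2,6,6-trimethylcyclohex-2-en-1-one
Conditions: 2-methylpropan-1-ol, p-TsOH·H2O (cat.), toluene, reflux, Dean–Stark trap
Reagents that add atoms: 2-methylpropan-1-ol, CC(C)CO
Why: Acid-catalysed vinylogous ester formation should occur at the carbonyl remote from the gem-dimethyl group, because the alcohol adds to the less hindered C=O, which leaves the hindered ketone free for step 3.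

Step 3
Reactants: 3 3-isobutoxy-2,6,6-trimethylcyclohex-2-en-1-one
Product: 5 2,4,4-trimethyl-3-vinylcyclohex-2-en-1-one, via vinyl carbinol 4 (not isolated)
Conditions: CH2=CHMgBr, anhydrous CeCl3, THF, −78 to 0 °C; then 2 M HCl, rt
Reagents that add atoms: vinylmagnesium bromide, C=C[Mg]Br; water, O
Why: Stork–Danheiser transposition, in which 1,2-addition of the vinyl nucleophile to the vinylogous ester carbonyl and acid hydrolysis of the enol ether with loss of water move the carbonyl to C1 and leave the vinyl group on C5.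

Step 4
Reactants: 5 2,4,4-trimethyl-3-vinylcyclohex-2-en-1-one
Product: 6 (R)-2,4,4-trimethyl-3-vinylcyclohex-2-en-1-ol
Conditions: (S)-1-methyl-3,3-diphenyltetrahydro-1H,3H-pyrrolo[1,2-c][1,3,2]oxazaborole ((S)-Me-CBS, cat.), catecholborane, toluene, −78 °C; then MeOH, aqueous NaOH wash
Reagents that add atoms: none
Why: CBS reduction, in which the catalyst treats the alkenyl arm as the large group and the CH2 arm as the small one, so the usual model predicts hydride delivery to the face that gives the R alcohol at C1, and catecholborane at low temperature leaves the diene untouched.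

Step 5
Reactants: 6 (R)-2,4,4-trimethyl-3-vinylcyclohex-2-en-1-ol
Product: 7 (R)-2,4,4-trimethyl-3-vinylcyclohex-2-en-1-yl acetate
Conditions: Ac2O, Et3N, 4-(dimethylamino)pyridine (cat.), CH2Cl2, 0 °C; chromatography on Et3N-buffered silica
Reagents that add atoms: acetic anhydride, CC(=O)OC(C)=O
Why: Standard acylation of a secondary allylic alcohol with retention at C1, which installs the C1 acetate of the target early and provides the face-directing group for step 6.

Step 6
Reactants: 7 (R)-2,4,4-trimethyl-3-vinylcyclohex-2-en-1-yl acetate; 8 4,4-diethoxybut-2-ynal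
Product: 9 1β-acetoxy-12,12-diethoxydrima-5,8-dien-11-al
Conditions: toluene, 2,6-di-tert-butyl-4-methylphenol (cat.), 90 °C, sealed tube
Reagents that add atoms: none
Why: Thermal normal-demand Diels–Alder reaction in which the s-cis diene C10=C5–C6=C7 of 7 adds suprafacially to the formyl-activated triple bond of 8 through a concerted, asynchronous transition state (C7–C8 bond leading), the closest known reaction being the cycloaddition of 1-vinyl-2,6,6-trimethylcyclohexene with acetylenic esters used for drimanes. Ring B is closed by this intermolecular [4+2] annulation, which forms C7–C8 and C9–C10 in one operation, brings in C11 and C12 at the aldehyde oxidation level (one free, one masked) and leaves the C5=C6 and C8=C9 bonds of a cyclohexa-1,4-diene for the later oxygenations. The only new stereocentre, quaternary C10, is controlled by the C1 acetoxy group, which should sit pseudoaxial to avoid allylic 1,2-strain with the C10 methyl and so shield one face; the dienophile adds anti to it and the methyl group ends up cis to the acetate. The required regioselectivity (formyl carbon on C9, acetal carbon on C8) should follow from the larger HOMO coefficient at the unsubstituted terminus C7, which bonds to the β-carbon of the ynal, and from placing the smaller formyl group next to the congested C10. The required facial selectivity rests on the C1 substituent alone, and chemoselectivity is not in question because 7 has no second diene and the acetal and acetate are inert at this temperature.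

Step 7
Reactants: 9 1β-acetoxy-12,12-diethoxydrima-5,8-dien-11-al
Product: 11 1β-acetoxy-12,12-diethoxydrim-8-ene-6α,11-diol, via bis-borane adduct 10 (not isolated)
Conditions: BH3·THF, THF, 0 °C to rt; then NaBO3·4H2O, THF/H2O, rt; used without chromatography on acidic silica
Reagents that add atoms: sodium perborate (NaBO3·4H2O, written as its peroxoborate anion), [Na+].OO[B-](O)(O)O
Why: Hydroboration–oxidation, in which borane first reduces the C11 aldehyde and then adds syn across the trisubstituted C5=C6 bond from the α face (opposite the axial C10 methyl and the β methyl on C4) with boron on C6, so that oxidation with retention should give 5α-H (trans ring fusion) and 6α-OH, while the tetrasubstituted C8=C9 bond flanked by two oxygenated carbons reacts more slowly.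

Step 8
Reactants: 11 1β-acetoxy-12,12-diethoxydrim-8-ene-6α,11-diol
Product: 12 1β-acetoxy-12,12-diethoxy-6α-hydroxydrim-8-en-11-al
Conditions: activated MnO2, CH2Cl2, rt
Reagents that add atoms: none
Why: Allylic oxidation with MnO2 should convert only the primary allylic C11 alcohol back to the conjugated aldehyde and leave the non-allylic secondary C6 alcohol untouched.

Step 9
Reactants: 12 1β-acetoxy-12,12-diethoxy-6α-hydroxydrim-8-en-11-al
Product: 13 1β-acetoxy-12,12-diethoxy-6α,11-bis(trimethylsilyloxy)drima-7,9(11)-diene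
Conditions: Me3SiCl, Et3N, ZnCl2 (cat.), toluene, 40 °C; used crude
Reagents that add atoms: chlorotrimethylsilane, C[Si](C)(C)Cl
Why: Soft enolisation of the enal (O-silylation, then loss of a γ-hydrogen from C7, the only γ position that carries hydrogen) should give the 1-silyloxy diene C7=C8–C9=C11–OSiMe3 and silylate the C6 hydroxyl as well, under chloride-based conditions chosen to spare the diethyl acetal and the C1 acetate; the enol ether geometry has no consequence and C6 carries a poor leaving group so that 1,2-elimination towards C6=C7 is not invited.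

Step 10
Reactants: 13 1β-acetoxy-12,12-diethoxy-6α,11-bis(trimethylsilyloxy)drima-7,9(11)-diene
Product: 15 1β-acetoxy-6α,9α-dihydroxydrim-7-ene-11,12-dial, via 9-silyloxy aldehyde 14 (not isolated)
Conditions: dimethyldioxirane, acetone/CH2Cl2, −78 to −30 °C; then 1 M HCl, THF, 0 °C
Reagents that add atoms: dimethyldioxirane, CC1(C)OO1; water, O
Why: Rubottom oxidation, in which oxygen is transferred to the electron-rich C9=C11 enol ether bond from the α face (anti to the axial C10 methyl) and silyl migration then places the tertiary oxygen at C9α and restores the C11 aldehyde with C7=C8 in place, after which the acid work-up cleaves both silyl ethers and the C12 acetal.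

Step 11
Reactants: 15 1β-acetoxy-6α,9α-dihydroxydrim-7-ene-11,12-dial
Product: 16 1β,6α-diacetoxy-9α-hydroxydrim-7-ene-11,12-dial
Conditions: Ac2O, pyridine, CH2Cl2, 0 °C
Reagents that add atoms: acetic anhydride, CC(=O)OC(C)=O
Why: Selective acylation of the secondary equatorial C6 hydroxyl, since the tertiary C9 hydroxyl, flanked by quaternary C10 and the formyl group, should not react without an acyl-transfer catalyst.

**Compound list**
1 | 4,4-dimethylcyclohexane-1,3-dione | CC1(C)CCC(=O)CC1=O | starting material
2 | 2,4,4-trimethylcyclohexane-1,3-dione (C2 epimerisable) | CC1C(=O)CCC(C)(C)C1=O | intermediate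
3 | 3-isobutoxy-2,6,6-trimethylcyclohex-2-en-1-one | CC(C)COC1=C(C)C(=O)C(C)(C)CC1 | intermediate
4 | 3-isobutoxy-2,6,6-trimethyl-1-vinylcyclohex-2-en-1-ol (racemic, formed as its alkoxide) | C=CC1(O)C(C)=C(OCC(C)C)CCC1(C)C | intermediate (not isolated)
5 | 2,4,4-trimethyl-3-vinylcyclohex-2-en-1-one | C=CC1=C(C)C(=O)CCC1(C)C | intermediate
6 | (R)-2,4,4-trimethyl-3-vinylcyclohex-2-en-1-ol | O[C@@H]1CCC(C)(C)C(C=C)=C1C | intermediate
7 | (R)-2,4,4-trimethyl-3-vinylcyclohex-2-en-1-yl acetate | CC(=O)O[C@@H]1CCC(C)(C)C(C=C)=C1C | intermediate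
8 | 4,4-diethoxybut-2-ynal | O=CC#CC(OCC)OCC | starting material
9 | 1β-acetoxy-12,12-diethoxydrima-5,8-dien-11-al (10β-methyl) | C1C(C(OCC)OCC)=C(C=O)[C@@]2(C)[C@H](OC(C)=O)CCC(C)(C)C2=C1 | intermediate
10 | 1β-acetoxy-6α-boranyl-11-boranyloxy-12,12-diethoxydrim-8-ene (5α-H) | B[C@H]1CC(C(OCC)OCC)=C(COB)[C@@]2(C)[C@H](OC(C)=O)CCC(C)(C)[C@H]12 | intermediate (not isolated)
11 | 1β-acetoxy-12,12-diethoxydrim-8-ene-6α,11-diol (5α-H) | O[C@H]1CC(C(OCC)OCC)=C(CO)[C@@]2(C)[C@H](OC(C)=O)CCC(C)(C)[C@H]12 | intermediate
12 | 1β-acetoxy-12,12-diethoxy-6α-hydroxydrim-8-en-11-al | O[C@H]1CC(C(OCC)OCC)=C(C=O)[C@@]2(C)[C@H](OC(C)=O)CCC(C)(C)[C@H]12 | intermediate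
13 | 1β-acetoxy-12,12-diethoxy-6α,11-bis(trimethylsilyloxy)drima-7,9(11)-diene (enol ether geometry not defined) | C[Si](C)(C)O[C@H]1C=C(C(OCC)OCC)C(=CO[Si](C)(C)C)[C@@]2(C)[C@H](OC(C)=O)CCC(C)(C)[C@H]12 | intermediate
14 | 1β-acetoxy-12,12-diethoxy-6α,9α-bis(trimethylsilyloxy)drim-7-en-11-al | C[Si](C)(C)O[C@H]1C=C(C(OCC)OCC)[C@](O[Si](C)(C)C)(C=O)[C@@]2(C)[C@H](OC(C)=O)CCC(C)(C)[C@H]12 | intermediate (not isolated)
15 | 1β-acetoxy-6α,9α-dihydroxydrim-7-ene-11,12-dial | O[C@H]1C=C(C=O)[C@](O)(C=O)[C@@]2(C)[C@H](OC(C)=O)CCC(C)(C)[C@H]12 | intermediate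
16 | 1β,6α-diacetoxy-9α-hydroxydrim-7-ene-11,12-dial | CC(=O)O[C@H]1C=C(C=O)[C@](O)(C=O)[C@@]2(C)[C@H](OC(C)=O)CCC(C)(C)[C@H]12 | target

**Step count**
Total: 11 steps. Longest linear sequence: 11 steps (1 to 16); 8 is bought and enters at step 6.

**Steps most likely to fail**

Step 6. The ynal may attack the wrong face of C10 if the small acetoxy group does not hold the pseudoaxial position, and the dienyl acetate may ionise or the ynal decompose before cycloaddition. The fallback changes the face-directing group to a bulky silyl ether and moves the acylation behind the ring closure. It sets out from 6. Silylation (t-BuMe2SiCl, imidazole, DMF) should give the (R)-tert-butyldimethylsilyl ether of the dienol F1. Cycloaddition of F1 with 8 under the conditions of step 6 should give 1β-(tert-butyldimethylsilyloxy)-12,12-diethoxydrima-5,8-dien-11-al F2. Desilylation (Bu4NF buffered with AcOH, THF, 0 °C) should give 12,12-diethoxy-1β-hydroxydrima-5,8-dien-11-al F3. Acetylation (Ac2O, Et3N, 4-(dimethylamino)pyridine) then returns to the route at 9.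

Step 7. Boron held on the C11 alkoxide may be delivered to the C8=C9 bond, and the acetate may be reduced slowly while the hindered C5=C6 bond reacts. The fallback separates carbonyl reduction from hydroboration and blocks O11. It sets out from 9. Luche reduction (NaBH4, CeCl3·7H2O, MeOH, −40 °C) should give 1β-acetoxy-12,12-diethoxydrima-5,8-dien-11-ol F4. Silylation (t-BuMe2SiCl, imidazole, CH2Cl2) should give its 11-tert-butyldimethylsilyl ether F5. Hydroboration (BH3·THF, 0 °C) should give the 6α-boranyl adduct F6, which NaBO3·4H2O oxidises to 1β-acetoxy-11-(tert-butyldimethylsilyloxy)-12,12-diethoxydrim-8-en-6α-ol F7. Desilylation (Bu4NF, THF) returns to the route at 11.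

Step 10. Oxygen may be transferred to C7 or the C7=C8 bond instead of C9, the acetal may ionise during the silylation that feeds this step, and the α-hydroxy aldehyde may undergo α-ketol rearrangement on acid work-up. The fallback replaces the dienol ether chemistry by a Schenck ene reaction on the tetrasubstituted alkene. It sets out from 11. Photooxygenation (O2, tetraphenylporphyrin, visible light, CH2Cl2, 0 °C) should add oxygen to C9 from the α face with abstraction of the axial 7α-hydrogen, giving 1β-acetoxy-12,12-diethoxy-9α-hydroperoxydrim-7-ene-6α,11-diol F8. Reduction with PPh3 should give 1β-acetoxy-12,12-diethoxydrim-7-ene-6α,9α,11-triol F9. Primary-selective oxidation (2,2,6,6-tetramethylpiperidin-1-oxyl, PhI(OAc)2, CH2Cl2) should give 1β-acetoxy-12,12-diethoxy-6α,9α-dihydroxydrim-7-en-11-al F10. Acetal hydrolysis (1 M HCl, THF, 0 °C) returns to the route at 15; this bypasses steps 8 to 10.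

**Further compounds**
F1 | step 6 | (R)-tert-butyldimethyl[(2,4,4-trimethyl-3-vinylcyclohex-2-en-1-yl)oxy]silane | CC(C)(C)[Si](C)(C)O[C@@H]1CCC(C)(C)C(C=C)=C1C
F2 | step 6 | 1β-(tert-butyldimethylsilyloxy)-12,12-diethoxydrima-5,8-dien-11-al | C1C(C(OCC)OCC)=C(C=O)[C@@]2(C)[C@H](O[Si](C)(C)C(C)(C)C)CCC(C)(C)C2=C1
F3 | step 6 | 12,12-diethoxy-1β-hydroxydrima-5,8-dien-11-al | C1C(C(OCC)OCC)=C(C=O)[C@@]2(C)[C@H](O)CCC(C)(C)C2=C1
F4 | step 7 | 1β-acetoxy-12,12-diethoxydrima-5,8-dien-11-ol | C1C(C(OCC)OCC)=C(CO)[C@@]2(C)[C@H](OC(C)=O)CCC(C)(C)C2=C1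
F5 | step 7 | 1β-acetoxy-11-(tert-butyldimethylsilyloxy)-12,12-diethoxydrima-5,8-diene | C1C(C(OCC)OCC)=C(CO[Si](C)(C)C(C)(C)C)[C@@]2(C)[C@H](OC(C)=O)CCC(C)(C)C2=C1
F6 | step 7 | 1β-acetoxy-6α-boranyl-11-(tert-butyldimethylsilyloxy)-12,12-diethoxydrim-8-ene | B[C@H]1CC(C(OCC)OCC)=C(CO[Si](C)(C)C(C)(C)C)[C@@]2(C)[C@H](OC(C)=O)CCC(C)(C)[C@H]12
F7 | step 7 | 1β-acetoxy-11-(tert-butyldimethylsilyloxy)-12,12-diethoxydrim-8-en-6α-ol | O[C@H]1CC(C(OCC)OCC)=C(CO[Si](C)(C)C(C)(C)C)[C@@]2(C)[C@H](OC(C)=O)CCC(C)(C)[C@H]12
F8 | step 10 | 1β-acetoxy-12,12-diethoxy-9α-hydroperoxydrim-7-ene-6α,11-diol | O[C@H]1C=C(C(OCC)OCC)[C@](OO)(CO)[C@@]2(C)[C@H](OC(C)=O)CCC(C)(C)[C@H]12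
F9 | step 10 | 1β-acetoxy-12,12-diethoxydrim-7-ene-6α,9α,11-triol | O[C@H]1C=C(C(OCC)OCC)[C@](O)(CO)[C@@]2(C)[C@H](OC(C)=O)CCC(C)(C)[C@H]12
F10 | step 10 | 1β-acetoxy-12,12-diethoxy-6α,9α-dihydroxydrim-7-en-11-al | O[C@H]1C=C(C(OCC)OCC)[C@](O)(C=O)[C@@]2(C)[C@H](OC(C)=O)CCC(C)(C)[C@H]12
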